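## Retrosynthetic overview

- Target 18 ⇐ tetra-MOM ether 17 ⇐ C3 boronate 16 ⇐ flav-3-ene 15. The C3 hydroxyl comes from copper-catalysed borylation of C3=C4 anti to the C2 aryl group, then oxidation; this borylation acts only on the aryl-conjugated alkene and spares the prenyl alkene.
- 15 ⇐ diene 14 by ring-closing metathesis (C3=C4). Ring C is the only ring built and closes after the key step; rings A and B are bought as arenes.
- The plan rests on C2, the benzylic carbon that carries ring B and is bonded to O1 and C3. 14 ⇐ phenol 8 + cinnamyl carbonate 12 by iridium-catalysed branched allylic etherification, which makes O1–C2 and sets C2.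
- 8 ⇐ phloroglucinol 1 (bis-MOM ether, tertiary propargyl ether, semihydrogenation/Claisen for the C8 prenyl group, ortho-formylation, Wittig). 12 ⇐ caffeic acid 9 (MOM protection, i-Bu2AlH, methyl chloroformate).

Key step: step 9

Assumption: the (Sa,Sc,Sc) phosphoramidite is taken to give the S ether 14, by analogy with the sense of induction of this catalyst family with cinnamyl carbonates; the antipodal ligand would be used if a model reaction showed the opposite sense.

Remark: flavan numbering is used (ring A = phloroglucinol-derived arene, ring B = catechol arene, ring C = pyran ring).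

## Route

Step 1
Reactants: 1 phloroglucinol
Product: 2 3,5-bis(methoxymethoxy)phenol
Conditions: MOMCl (2.1 equiv), i-Pr2NEt (2.5 equiv), DMF, 0 °C → rt; chromatography
Reagents that add atoms: chloromethyl methyl ether, COCCl
Why: Statistical Williamson-type O-alkylation of a symmetrical triol with two equivalents of MOMCl, the bis-ether being separated from mono- and tris-ethers by chromatography; no regiochemical question arises because the three hydroxyls are equivalent.

Step 2
Reactants: 2 3,5-bis(methoxymethoxy)phenol; 3 3-chloro-3-methylbut-1-yne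
Product: 4 1,3-bis(methoxymethoxy)-5-[(2-methylbut-3-yn-2-yl)oxy]benzene
Conditions: 3 (1.3 equiv), DBU (1.4 equiv), CuCl2·2H2O (0.5 mol%), MeCN, 0 °C
Reagents that add atoms: none
Why: Copper-catalysed O-alkylation of the phenol by the tertiary propargylic chloride (substitution through a copper acetylide-derived intermediate) should give the hindered tertiary aryl ether at 0 °C, below the temperature at which C-alkylation or chromene formation sets in.

Step 3
Reactants: 4 1,3-bis(methoxymethoxy)-5-[(2-methylbut-3-yn-2-yl)oxy]benzene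
Product: 6 3,5-bis(methoxymethoxy)-2-(3-methylbut-2-en-1-yl)phenol, via 1,1-dimethylallyl aryl ether 5 (not isolated)
Conditions: H2 (1 atm), Pd/CaCO3 poisoned with Pb(OAc)2, quinoline, EtOAc, rt; filter; then PhMe, 100 °C
Reagents that add atoms: none
Why: Semihydrogenation of the terminal alkyne over poisoned palladium gives the 1,1-dimethylallyl ether, whose aromatic Claisen rearrangement ([3,3]-sigmatropic) transfers the allyl unit with allylic inversion to an ortho carbon (C2 and C6 are equivalent) and so gives the linear prenyl group after tautomerisation, with no para or O-alkylated isomer possible.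

Step 4
Reactants: 6 3,5-bis(methoxymethoxy)-2-(3-methylbut-2-en-1-yl)phenol
Product: 7 2-hydroxy-4,6-bis(methoxymethoxy)-3-(3-methylbut-2-en-1-yl)benzaldehyde
Conditions: MgCl2 (2 equiv), Et3N (4 equiv), (CH2O)n (6 equiv), MeCN, 80 °C
Reagents that add atoms: paraformaldehyde (formaldehyde), C=O
Why: Magnesium phenoxide-directed ortho-formylation (Casnati–Skattebøl reaction; hydroxymethylation, then hydride transfer to a second formaldehyde) can only occur at C6, the one free position ortho to the hydroxyl, and its basic medium leaves MOM ethers and the prenyl alkene alone.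

Step 5
Reactants: 7 2-hydroxy-4,6-bis(methoxymethoxy)-3-(3-methylbut-2-en-1-yl)benzaldehyde
Product: 8 3,5-bis(methoxymethoxy)-2-(3-methylbut-2-en-1-yl)-6-vinylphenol
Conditions: Ph3PCH3Br (2.5 equiv), KOt-Bu (2.5 equiv), THF, 0 °C → rt
Reagents that add atoms: methyltriphenylphosphonium bromide, C[P+](c1ccccc1)(c1ccccc1)c1ccccc1.[Br-]
Why: Wittig methylenation, in which one equivalent of ylide is spent on the phenol and the excess converts the aldehyde of the phenoxide into the vinyl group, while MOM ethers and the prenyl alkene are inert to the ylide.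

Step 6
Reactants: 9 caffeic acid
Product: 10 methoxymethyl (E)-3-[3,4-bis(methoxymethoxy)phenyl]prop-2-enoate
Conditions: MOMCl (3.6 equiv), i-Pr2NEt (4 equiv), CH2Cl2/DMF, 0 °C → rt
Reagents that add atoms: chloromethyl methyl ether, COCCl
Why: Exhaustive O-alkylation of both phenols and the carboxylate with MOMCl protects the catechol and turns the acid into a reducible MOM ester in one operation, leaving the E alkene as it is.

Step 7
Reactants: 10 methoxymethyl (E)-3-[3,4-bis(methoxymethoxy)phenyl]prop-2-enoate
Product: 11 (E)-3-[3,4-bis(methoxymethoxy)phenyl]prop-2-en-1-ol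
Conditions: i-Bu2AlH (3 equiv), CH2Cl2, −78 → −20 °C; aq. potassium sodium tartrate
Reagents that add atoms: none
Why: i-Bu2AlH reduces the conjugated ester in the 1,2 sense to the allylic alcohol without touching the acetal protecting groups or the E geometry.

Step 8
Reactants: 11 (E)-3-[3,4-bis(methoxymethoxy)phenyl]prop-2-en-1-ol
Product: 12 (E)-3-[3,4-bis(methoxymethoxy)phenyl]allyl methyl carbonate
Conditions: ClCO2Me (1.3 equiv), pyridine, CH2Cl2, 0 °C
Reagents that add atoms: methyl chloroformate, COC(=O)Cl
Why: Acylation of the primary allylic alcohol with methyl chloroformate and pyridine gives the carbonate leaving group needed for ionisation by iridium.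

Step 9
Reactants: 8 3,5-bis(methoxymethoxy)-2-(3-methylbut-2-en-1-yl)-6-vinylphenol; 12 (E)-3-[3,4-bis(methoxymethoxy)phenyl]allyl methyl carbonate
Product: 14 1-{[(1S)-1-[3,4-bis(methoxymethoxy)phenyl]prop-2-en-1-yl]oxy}-3,5-bis(methoxymethoxy)-2-(3-methylbut-2-en-1-yl)-6-vinylbenzene (branched S ether), via lithium phenoxide 13 (not isolated)
Conditions: 8, LiN(SiMe3)2 (1.0 equiv), THF, 0 °C; then 12 (1.3 equiv), [Ir(cod)Cl]2 (2 mol%), (Sa,Sc,Sc)-BINOL-derived N,N-bis(1-phenylethyl)phosphoramidite (4 mol%, pre-activated with n-PrNH2, volatiles removed), THF, rt → 50 °C; Et3N-deactivated silica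
Reagents that add atoms: none
Why: Oxidative addition of carbonate 12 to the cyclometalated univalent iridium phosphoramidite complex (with loss of CO2 and methoxide) gives a trivalent allyliridium species, and the lithium phenoxide oxygen attacks its aryl-bearing terminus from the face opposite the metal, forming the O1–C2 bond. The closest known reaction is the iridium–phosphoramidite-catalysed enantioselective allylic etherification of cinnamyl carbonates with alkali phenoxides, ortho-substituted ones included, applied here to a phenoxide with both ortho positions occupied. No ring is closed. The C2 stereocentre is set by the ligand, which fixes the allyl face bound to iridium; the (Sa,Sc,Sc) ligand is expected to give the S ether, the arrangement that becomes 2R in the flavan. The step needs branched over linear selectivity, secured by the catalyst's preference for the substituted terminus and reinforced by the electron-rich ring B, and O- over C-allylation, secured by the hard lithium phenoxide in THF and by the two MOM groups flanking the only unsubstituted ring A carbon (the future C6). The reaction is stopped at full conversion of 13 so that the catalyst cannot re-ionise the branched ether.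

Step 10
Reactants: 14 branched S ether
Product: 15 (2S)-2-[3,4-bis(methoxymethoxy)phenyl]-5,7-bis(methoxymethoxy)-8-(3-methylbut-2-en-1-yl)-2H-chromene
Conditions: second-generation Grubbs catalyst (5 mol%), CH2Cl2 (0.01 M), 40 °C, dark
Reagents that add atoms: none
Why: Ring-closing olefin metathesis joins the two monosubstituted vinyl groups into the six-membered ring C (C3=C4) with loss of ethylene; the trisubstituted prenyl alkene initiates far more slowly and could only close a seven-membered ring, and C2 is not touched.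

Step 11
Reactants: 15 (2S)-2-[3,4-bis(methoxymethoxy)phenyl]-5,7-bis(methoxymethoxy)-8-(3-methylbut-2-en-1-yl)-2H-chromene
Product: 16 2-[(2S,3S)-2-[3,4-bis(methoxymethoxy)phenyl]-5,7-bis(methoxymethoxy)-8-(3-methylbut-2-en-1-yl)chroman-3-yl]-4,4,5,5-tetramethyl-1,3,2-dioxaborolane (2,3-trans)
Conditions: B2pin2 (1.3 equiv), (SIMes)CuCl (5 mol%; SIMes = 1,3-dimesitylimidazolidin-2-ylidene), NaOt-Bu (10 mol%), MeOH (2 equiv), THF, rt
Reagents that add atoms: bis(pinacolato)diboron, CC1(C)OB(OC1(C)C)B1OC(C)(C)C(C)(C)O1
Why: Copper-catalysed protoboration of an aryl-conjugated cyclic alkene: the copper–boryl species adds syn across C3=C4 with boron at C3 and copper at benzylic C4 from the face anti to the C2 aryl group, which sets C3 trans to C2, and methanol protonates C4–Cu with retention, while the isolated trisubstituted prenyl alkene is not a substrate for borylcupration (a dialkylborane such as 9-BBN would be expected to attack it at least as fast as the ring alkene).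

Step 12
Reactants: 16 C3 pinacol boronate
Product: 17 (2R,3S)-2-[3,4-bis(methoxymethoxy)phenyl]-5,7-bis(methoxymethoxy)-8-(3-methylbut-2-en-1-yl)chroman-3-ol
Conditions: NaBO3·4H2O (5 equiv), THF/H2O (1:1), rt
Reagents that add atoms: sodium perborate (peroxoborate in water), [Na+].OO[B-](O)(O)O
Why: Oxidation of the C–B bond by peroxoborate proceeds by 1,2-migration of C3 from boron to oxygen with retention, so the 2,3-trans relationship is kept, and the weakly basic medium is chosen to avoid β-elimination of the O1 aryloxide from the boronate.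

Step 13
Reactants: 17 (2R,3S)-2-[3,4-bis(methoxymethoxy)phenyl]-5,7-bis(methoxymethoxy)-8-(3-methylbut-2-en-1-yl)chroman-3-ol
Product: 18 8-prenylcatechin, (2R,3S)-2-(3,4-dihydroxyphenyl)-8-(3-methylbut-2-en-1-yl)chromane-3,5,7-triol
Conditions: HCl (0.5 M in MeOH), 0 °C → rt, argon
Reagents that add atoms: none
Why: Acid-catalysed transacetalisation with methanol removes the four aryl MOM ethers as dimethoxymethane, and the dilute acid at or below room temperature is meant to leave the prenyl alkene, the C3 alcohol and the C2 and C3 stereocentres untouched.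

## Compound list

1 | phloroglucinol | Oc1cc(O)cc(O)c1 | starting material
2 | 3,5-bis(methoxymethoxy)phenol | COCOc1cc(O)cc(OCOC)c1 | intermediate
3 | 3-chloro-3-methylbut-1-yne | CC(C)(Cl)C#C | starting material
4 | 1,3-bis(methoxymethoxy)-5-[(2-methylbut-3-yn-2-yl)oxy]benzene | C#CC(C)(C)Oc1cc(OCOC)cc(OCOC)c1 | intermediate
5 | 1,3-bis(methoxymethoxy)-5-[(2-methylbut-3-en-2-yl)oxy]benzene (not isolated) | C=CC(C)(C)Oc1cc(OCOC)cc(OCOC)c1 | intermediate
6 | 3,5-bis(methoxymethoxy)-2-(3-methylbut-2-en-1-yl)phenol | CC(C)=CCc1c(O)cc(OCOC)cc1OCOC | intermediate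
7 | 2-hydroxy-4,6-bis(methoxymethoxy)-3-(3-methylbut-2-en-1-yl)benzaldehyde | CC(C)=CCc1c(O)c(C=O)c(OCOC)cc1OCOC | intermediate
8 | 3,5-bis(methoxymethoxy)-2-(3-methylbut-2-en-1-yl)-6-vinylphenol | CC(C)=CCc1c(OCOC)cc(OCOC)c(C=C)c1O | intermediate
9 | caffeic acid, (E)-3-(3,4-dihydroxyphenyl)prop-2-enoic acid | OC(=O)/C=C/c1ccc(O)c(O)c1 | starting material
10 | methoxymethyl (E)-3-[3,4-bis(methoxymethoxy)phenyl]prop-2-enoate | COCOC(=O)/C=C/c1ccc(OCOC)c(OCOC)c1 | intermediate
11 | (E)-3-[3,4-bis(methoxymethoxy)phenyl]prop-2-en-1-ol | OC/C=C/c1ccc(OCOC)c(OCOC)c1 | intermediate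
12 | (E)-3-[3,4-bis(methoxymethoxy)phenyl]allyl methyl carbonate | COC(=O)OC/C=C/c1ccc(OCOC)c(OCOC)c1 | intermediate
13 | lithium 3,5-bis(methoxymethoxy)-2-(3-methylbut-2-en-1-yl)-6-vinylphenoxide (not isolated) | [Li+].[O-]c1c(CC=C(C)C)c(OCOC)cc(OCOC)c1C=C | intermediate
14 | 1-{[(1S)-1-[3,4-bis(methoxymethoxy)phenyl]prop-2-en-1-yl]oxy}-3,5-bis(methoxymethoxy)-2-(3-methylbut-2-en-1-yl)-6-vinylbenzene | CC(C)=CCc1c(OCOC)cc(OCOC)c(C=C)c1O[C@H](c1ccc(OCOC)c(OCOC)c1)C=C | intermediate
15 | (2S)-2-[3,4-bis(methoxymethoxy)phenyl]-5,7-bis(methoxymethoxy)-8-(3-methylbut-2-en-1-yl)-2H-chromene | CC(C)=CCc1c(OCOC)cc(OCOC)c2c1O[C@H](c1ccc(OCOC)c(OCOC)c1)C=C2 | intermediate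
16 | 2-[(2S,3S)-2-[3,4-bis(methoxymethoxy)phenyl]-5,7-bis(methoxymethoxy)-8-(3-methylbut-2-en-1-yl)chroman-3-yl]-4,4,5,5-tetramethyl-1,3,2-dioxaborolane | CC(C)=CCc1c(OCOC)cc(OCOC)c2c1O[C@H](c1ccc(OCOC)c(OCOC)c1)[C@@H](B1OC(C)(C)C(C)(C)O1)C2 | intermediate
17 | (2R,3S)-2-[3,4-bis(methoxymethoxy)phenyl]-5,7-bis(methoxymethoxy)-8-(3-methylbut-2-en-1-yl)chroman-3-ol | CC(C)=CCc1c(OCOC)cc(OCOC)c2c1O[C@H](c1ccc(OCOC)c(OCOC)c1)[C@@H](O)C2 | intermediate
18 | 8-prenylcatechin, (2R,3S)-2-(3,4-dihydroxyphenyl)-8-(3-methylbut-2-en-1-yl)chromane-3,5,7-triol | CC(C)=CCc1c(O)cc(O)c2c1O[C@H](c1ccc(O)c(O)c1)[C@@H](O)C2 | target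

## Step count and risks

Total steps: 13. Longest linear sequence: 10 (steps 1–5 and 9–13).

**Step 9 (key step).** Attack of the doubly ortho-substituted phenoxide on the allyliridium intermediate may be slow. Linear ether formation, C-allylation at the free ring A carbon and iridium-mediated re-ionisation of the electron-rich branched ether could then take over, with loss of regioselectivity and enantiomeric purity.

Fallback (sets out from 11 and 8, returns at 14): the O1–C2 bond is made by SN2 opening of an enantiopure epoxide instead. Sharpless asymmetric epoxidation of 11 (Ti(Oi-Pr)4, L-(+)-diisopropyl tartrate, t-BuOOH, 4 Å sieves, CH2Cl2, −20 °C) should give [(2S,3S)-3-[3,4-bis(methoxymethoxy)phenyl]oxiran-2-yl]methanol F1. The sodium phenoxide of 8 (NaOH, H2O/dioxane, 70 °C) should open it at the benzylic carbon with inversion to give (2S,3R)-3-[3,4-bis(methoxymethoxy)phenyl]-3-[3,5-bis(methoxymethoxy)-2-(3-methylbut-2-en-1-yl)-6-vinylphenoxy]propane-1,2-diol F2. 1,1'-Thiocarbonyldiimidazole (DMAP, THF, rt) should convert the diol into (4S)-4-{(R)-[3,4-bis(methoxymethoxy)phenyl][3,5-bis(methoxymethoxy)-2-(3-methylbut-2-en-1-yl)-6-vinylphenoxy]methyl}-1,3-dioxolane-2-thione F3. Corey–Winter olefination with 1,3-dimethyl-2-phenyl-1,3,2-diazaphospholidine (THF, 40 °C) then removes CO2 and sulfur and leaves the terminal alkene of 14.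

**Step 11.** Borylcupration may be sluggish on an alkene attached to the trioxygenated, electron-rich ring A and flanked by the 5-OMOM group. The basic medium could also trigger β-elimination of the O1 aryloxide from the C3 boronate, and forcing conditions could erode the C2 configuration by electrocyclic opening of the chromene.

Fallback (sets out from 2, returns at 17): bromine is carried at C8 in place of the prenyl group, so that no second alkene is present and plain borane can be used.
- 2 is ortho-formylated (MgCl2, Et3N, (CH2O)n, MeCN, 80 °C) to 2-hydroxy-4,6-bis(methoxymethoxy)benzaldehyde F4.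
- Bromination ortho to the hydroxyl (NBS, MeCN, 0 °C) should give 3-bromo-2-hydroxy-4,6-bis(methoxymethoxy)benzaldehyde F5.
- Wittig methylenation (Ph3PCH3Br, KOt-Bu, THF) gives 2-bromo-3,5-bis(methoxymethoxy)-6-vinylphenol F6.
- The conditions of step 9 with 12 should give 2-bromo-1-{[(1S)-1-[3,4-bis(methoxymethoxy)phenyl]prop-2-en-1-yl]oxy}-3,5-bis(methoxymethoxy)-6-vinylbenzene F7.
- The conditions of step 10 should give (2S)-8-bromo-2-[3,4-bis(methoxymethoxy)phenyl]-5,7-bis(methoxymethoxy)-2H-chromene F8.
- Classical hydroboration of the flav-3-ene anti to the C2 aryl group (BH3·THF, 0 °C; then NaBO3·4H2O) should give (2R,3S)-8-bromo-2-[3,4-bis(methoxymethoxy)phenyl]-5,7-bis(methoxymethoxy)chroman-3-ol F9.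
- t-BuLi (3 equiv, THF, −78 °C; alkoxide formation, then bromine–lithium exchange), CuBr·SMe2 and prenyl bromide install the C8 prenyl group and give 17.

**Step 13.** While the last MOM groups are still being cleaved, the acid may add the 7-hydroxyl or methanol to the prenyl alkene (closure of a dimethylchroman ring) or open the O1–C2 bond with epimerisation at C2.

Fallback (sets out from 17, returns at 18): the acetals are exchanged for silyl ethers under aprotic, buffered conditions and the silyl ethers are then removed with fluoride. Et3SiOTf and 2,2'-bipyridyl (CH2Cl2, 0 °C) should convert the four aryl MOM ethers into triethylsilyl ethers and silylate the C3 hydroxyl, giving (2R,3S)-2-[3,4-bis(triethylsilyloxy)phenyl]-8-(3-methylbut-2-en-1-yl)-3,5,7-tris(triethylsilyloxy)chromane F10. Et3N·3HF (THF, rt) then gives 18.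

## Further compounds

F1 | step 9 | [(2S,3S)-3-[3,4-bis(methoxymethoxy)phenyl]oxiran-2-yl]methanol | OC[C@@H]1O[C@H]1c1ccc(OCOC)c(OCOC)c1
F2 | step 9 | (2S,3R)-3-[3,4-bis(methoxymethoxy)phenyl]-3-[3,5-bis(methoxymethoxy)-2-(3-methylbut-2-en-1-yl)-6-vinylphenoxy]propane-1,2-diol | OC[C@H](O)[C@H](Oc1c(CC=C(C)C)c(OCOC)cc(OCOC)c1C=C)c1ccc(OCOC)c(OCOC)c1
F3 | step 9 | (4S)-4-{(R)-[3,4-bis(methoxymethoxy)phenyl][3,5-bis(methoxymethoxy)-2-(3-methylbut-2-en-1-yl)-6-vinylphenoxy]methyl}-1,3-dioxolane-2-thione | S=C1OC[C@H](O1)[C@H](Oc1c(CC=C(C)C)c(OCOC)cc(OCOC)c1C=C)c1ccc(OCOC)c(OCOC)c1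
F4 | step 11 | 2-hydroxy-4,6-bis(methoxymethoxy)benzaldehyde | O=Cc1c(O)cc(OCOC)cc1OCOC
F5 | step 11 | 3-bromo-2-hydroxy-4,6-bis(methoxymethoxy)benzaldehyde | O=Cc1c(O)c(Br)c(OCOC)cc1OCOC
F6 | step 11 | 2-bromo-3,5-bis(methoxymethoxy)-6-vinylphenol | C=Cc1c(O)c(Br)c(OCOC)cc1OCOC
F7 | step 11 | 2-bromo-1-{[(1S)-1-[3,4-bis(methoxymethoxy)phenyl]prop-2-en-1-yl]oxy}-3,5-bis(methoxymethoxy)-6-vinylbenzene | Brc1c(OCOC)cc(OCOC)c(C=C)c1O[C@H](c1ccc(OCOC)c(OCOC)c1)C=C
F8 | step 11 | (2S)-8-bromo-2-[3,4-bis(methoxymethoxy)phenyl]-5,7-bis(methoxymethoxy)-2H-chromene | Brc1c(OCOC)cc(OCOC)c2c1O[C@H](c1ccc(OCOC)c(OCOC)c1)C=C2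
F9 | step 11 | (2R,3S)-8-bromo-2-[3,4-bis(methoxymethoxy)phenyl]-5,7-bis(methoxymethoxy)chroman-3-ol | Brc1c(OCOC)cc(OCOC)c2c1O[C@H](c1ccc(OCOC)c(OCOC)c1)[C@@H](O)C2
F10 | step 13 | (2R,3S)-2-[3,4-bis(triethylsilyloxy)phenyl]-8-(3-methylbut-2-en-1-yl)-3,5,7-tris(triethylsilyloxy)chromane | CC(C)=CCc1c(O[Si](CC)(CC)CC)cc(O[Si](CC)(CC)CC)c2c1O[C@H](c1ccc(O[Si](CC)(CC)CC)c(O[Si](CC)(CC)CC)c1)[C@@H](O[Si](CC)(CC)CC)C2
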